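Remark on the chemistry: the target (C25H32O7) has no stereocentre, and the two coupling partners and the coupled ester of the key step match it atom by atom (ring B: carboxyl at C1, methoxy at C2, oxygen or boron at C4, pentyl at C6). It is assumed that the pinacol boronate can be unmasked in the flask in which it is made, that the acid partner is the one used in excess, and that the acid-labile ester is removed before the hydrogenolysis so that the last step is neutral.

## Structural features

The target is a depside in which two benzene rings are joined by a single aryl ester and by nothing else. Ring A is a 2,4-dihydroxy-6-pentylbenzoyl unit whose carbonyl carbon is bonded to the oxygen on C4 of ring B, a 2-methoxy-6-pentylbenzoic acid. There is no stereocentre and no ring other than the two arenes, so the task is one of regiochemistry and of telling apart five oxygen functions (two phenols, one methyl ether, one aryl ester, one free acid). Both carbonyl carbons are flanked by two ortho substituents (oxygen at C2 and pentyl at C6 in each ring), which makes attack at carbon slow; this is the real difficulty of the ester bond. The fragile parts are the aryl ester, an acyl donor that will not survive hydroxide or alkoxide; the electron-rich resorcinol of ring A, open to oxidation and electrophiles; and the ring B methyl ether ortho to a carboxyl group, which strong Lewis acids would cleave. The key step uses the fact that C4 of ring B is the only ring carbon whose two neighbours (C3 and C5) both carry hydrogen, so a sterically governed C–H borylation puts boron where the ester oxygen must go. It also uses the fact that the carboxylate oxygen of ring A is exposed although its carbonyl carbon is not, so the ester is closed at the O–C4 (aryl) bond and not at the acyl carbon.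

## Logic of the disconnections

16 to 15. The two benzyl–oxygen bonds on the ring A phenols are cut. Hydrogenolysis as the last step is neutral, leaves only a volatile hydrocarbon beside the product and spares the aryl ester. The demand is that nothing else in 15 is reducible under mild conditions, which holds.

15 to 14. The oxygen–tert-butyl bond of the ring B ester is cut. Acidolysis proceeds through the alkyl cation and never touches a carbonyl carbon, so the depside link is not at risk. The demand is that the benzyl ethers survive a short exposure to acid.

14 to 13 and 8. The bond between the ester oxygen and C4 of ring B is cut, not the acyl–oxygen bond. The crowded carbonyl carbon of 13 is then never attacked, and the molecule falls into two fragments of equal size, each three steps from a commercial material. The forward step must be an oxidative carbon–oxygen coupling that prefers a carboxylate over water and over self-coupling of the boron partner, so neither fragment may carry a free phenol.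

8 to 5 and 6 (through 7). The C4–boron bond is cut back to a C–H bond. This removes the need for any pre-installed handle at a position that electrophilic substitution cannot reach, since C4 is meta to the methoxy group. The forward step must select C4 over C3 and C5 on steric grounds alone, and the ester group must offer no aromatic C–H bond of its own, which fixes the choice of a tert-butyl ester.

5 to 4. The oxygen–tert-butyl bond is cut. Because the acid is di-ortho-substituted, the forward step must alkylate the carboxyl oxygen and not pass through an acyl intermediate.

4 to 1 and 2 (through 3). The bond between the benzylic carbon and the second carbon of the pentyl chain is cut. The ring, the methoxy group and the carboxyl group then all come from one commercial arene, and the chain is completed by a four-carbon electrophile. The forward step needs selective deprotonation of the methyl group ortho to the carboxylate.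

13 to 12. The acid is traced back to the aldehyde, one oxidation level lower. The forward oxidation must not halogenate or otherwise oxidise the electron-rich ring.

12 to 10 (through 11). The bond between ring A and its carbonyl carbon is cut. The forward electrophilic formylation must go to the position next to the pentyl group (para to one ether, ortho to the other) and not between the two ethers.

10 to 9. The two benzyl–oxygen bonds are cut to the commercial resorcinol 9, which already carries the pentyl chain. The benzyl groups are chosen because they survive formylation, oxidation and the copper coupling and leave together in the last step.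

## Other disconnections considered

Alternative 1: The cut dissolves ring A at C1–C2 and C5–C6. C1, C6, the carbonyl carbon and the pentyl chain come from an oct-2-ynoyl group already esterified to the ring B oxygen, benzyl 2-methoxy-4-(oct-2-ynoyloxy)-6-pentylbenzoate A1. C2 to C5 come from 1-methoxy-1,3-bis(trimethylsilyloxy)buta-1,3-diene A2. Heating A1 with A2 should give, by [4+2] cycloaddition, 1,4-loss of methanol and acidic desilylation, benzyl 4-(2,4-dihydroxy-6-pentylbenzoyloxy)-2-methoxy-6-pentylbenzoate A3. One hydrogenolysis of the benzyl ester of A3 would then finish.
- In its favour: the ester bond is made while the acyl partner is still a slim alkynoic acid, so the hindrance problem disappears. Ring A never needs protecting groups. The polarity of the partners (nucleophilic CH2 terminus of A2, electrophilic pentyl-bearing β-carbon of A1) points to the right regiochemistry.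
- Against it: a β-alkyl ynoate is a sluggish dienophile and A2 tolerates neither long heating nor traces of acid. A1 is an aryl ester and thus an acylating agent, so the nucleophilic diene can attack the ester carbonyl and expel the ring B phenoxide, which would destroy the link the plan is meant to keep. Aromatisation can also occur by loss of the silyloxy group in place of the methoxy group, leaving a methyl ether at C2 of ring A in place of the free phenol of A3. The phenol of ring B that carries the octynoate must be made first, so the sequence is linear.
- Comparison: on protecting-group and end-game economy alternative 1 is the better plan (one deprotection after the key step against two, no benzyl ethers on ring A). On convergence the chosen plan is better (two arms of three steps against one chain through ring B). On mechanism the chosen coupling loses material only through side reactions of the boron partner, whereas here the main competing path consumes the ester itself, so the chosen plan is judged safer. The total step count is about equal.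

Alternative 2: The cut dissolves ring B at C3–C4 and C5–C6. C1, C2, C3 and C6 with their substituents come from benzyl 4-methoxy-2-oxo-6-pentyl-2H-pyran-5-carboxylate A4. C4 with its oxygen and C5 come from 1,1-bis(trimethylsilyloxy)ethene A5. Heating A4 with A5 should give a bridged lactone by inverse-demand [4+2] addition. This lactone should extrude carbon dioxide, lose a silanol and, after desilylation, give benzyl 4-hydroxy-2-methoxy-6-pentylbenzoate A6.
- In its favour: all four substituents of ring B are placed by construction. The CH2 carbon of A5 should add to C6 of the pyrone A4, which is β to the ester carbonyl and the vinylogous terminus of the lactone carbonyl, so one regioisomer is expected. The benzyl ester matches the benzyl ethers of 13, so after ester formation one hydrogenolysis would release the acid and both phenols.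
- Against it: the alternative makes only ring B. The depside bond would still have to be formed by acylating A6 with 13 at the shielded carbonyl carbon, so the central problem is moved, not solved. The 4-methoxy group feeds electron density into the pyrone and lowers its reactivity as an electron-poor diene, so high temperature is likely, and A5 is sensitive to heat and moisture. A4 is not commercial and needs its own synthesis, including a regioselective O-methylation of a 4-hydroxypyranone precursor.
- Comparison: on the end game alternative 2 is better (one global hydrogenolysis against two deprotections). On regiocontrol of the C4 substituent the two plans are equal: both aim at a single isomer, one through polarity and the other through sterics. On the ester bond and on the length of the ring B arm (three steps from 1) the chosen plan is better.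

Alternative 3: The cut is the bond between C6 of ring B and the first carbon of its pentyl chain, made last on the assembled depside. The partners are 4-[2,4-bis(benzyloxy)-6-pentylbenzoyloxy]-2-methoxybenzoic acid A7 and potassium pentyltrifluoroborate A8. With Pd(OAc)2, an N-acetyl amino acid ligand and Ag2CO3 they should give 4-[2,4-bis(benzyloxy)-6-pentylbenzoyloxy]-2-methoxy-6-pentylbenzoic acid A9. A9 is the same compound as 15 and needs only hydrogenolysis.
- In its favour: ring B would start from a simple benzoate that lacks the pentyl chain. C6 is the only ortho C–H of the directing carboxylate in A7, so site selectivity within ring B is not in doubt. The chain enters late, which suits analogue work.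
- Against it: after carboxylate-directed palladation at divalent palladium, a primary alkyl group with β-hydrogens must be transferred and reductively eliminated, and β-hydride elimination and protodeboronation of A8 compete. Stoichiometric silver and heat meet an aryl ester, two benzyl ethers and the electron-rich ring A, whose C3 and C5 are open to electrophilic palladation. The substrate is the complete depside, so losses are costly. A7 itself still needs the hindered ester bond and an orthogonal carboxyl protecting group, so no step is saved.
- Comparison: the end game is equal (A9 is 15). For late variation of the chain alternative 3 is better. On mechanism the chosen plan places its least certain step at the fragment coupling, with simple partners and sub-stoichiometric copper in place of stoichiometric silver, and is judged better. On step economy the two are about equal.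

Key step: step 7

## Route

Step 1
Reactants: 1 2-methoxy-6-methylbenzoic acid; 2 1-iodobutane
Product: 4 2-methoxy-6-pentylbenzoic acid, via dilithiated acid 3 (not isolated)
Conditions: LiN(i-Pr)2 (2.3 equiv), THF, −78 → 0 °C; then 2 (1.2 equiv), −78 °C → rt; aq. HCl
Reagents that add atoms: none
Why: Lateral (benzylic) lithiation: the first equivalent of lithium diisopropylamide forms the carboxylate and the second removes a proton from the ortho methyl group; the dianion should then be alkylated at carbon by the primary iodide (SN2), turning methyl into pentyl. The amide base does not add to the carboxylate and leaves the ring C–H bonds alone.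

Step 2
Reactants: 4 2-methoxy-6-pentylbenzoic acid
Product: 5 tert-butyl 2-methoxy-6-pentylbenzoate
Conditions: tert-butyl 2,2,2-trichloroacetimidate (2 equiv), BF3·OEt2 (cat.), CH2Cl2/cyclohexane, rt
Reagents that add atoms: tert-butyl 2,2,2-trichloroacetimidate, CC(C)(C)OC(=N)C(Cl)(Cl)Cl
Why: Acid-catalysed O-alkylation of the carboxylic acid by the tert-butyl cation released from the imidate; the bond forms at the carboxyl oxygen, so the two ortho substituents that block addition to the carbonyl carbon should not matter.

Step 3
Reactants: 5 tert-butyl 2-methoxy-6-pentylbenzoate; 6 bis(pinacolato)diboron
Product: 8 [4-(tert-butoxycarbonyl)-3-methoxy-5-pentylphenyl]boronic acid, via aryl pinacol boronate 7 (not isolated)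
Conditions: [Ir(OMe)(cod)]2 (1.5 mol %), 4,4'-di-tert-butyl-2,2'-bipyridine (3 mol %), 6 (1.0 equiv), THF, 80 °C (sealed); evaporate; NaIO4, NH4OAc, acetone/H2O, rt
Reagents that add atoms: water, O
Why: Iridium-catalysed aromatic C–H borylation is ruled by sterics and avoids C–H bonds next to a substituent; C3 is beside methoxy and C5 beside pentyl, so only C4 should react, and the tert-butyl ester offers no aromatic C–H. Periodate then cleaves the pinacol released in the hydrolysis equilibrium, so the boronic acid should be freed under buffered, near-neutral conditions that spare the tert-butyl ester.

Step 4
Reactants: 9 olivetol (5-pentylbenzene-1,3-diol)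
Product: 10 1,3-bis(benzyloxy)-5-pentylbenzene
Conditions: BnBr (2.3 equiv), K2CO3, DMF, rt → 60 °C
Reagents that add atoms: benzyl bromide, BrCc1ccccc1
Why: Williamson ether synthesis on both phenoxides; the benzyl ethers remove every free O–H from ring A before the copper coupling and are shed together at the end.

Step 5
Reactants: 10 1,3-bis(benzyloxy)-5-pentylbenzene
Product: 12 2,4-bis(benzyloxy)-6-pentylbenzaldehyde, via aryl iminium chloride 11 (not isolated)
Conditions: POCl3, DMF, 0 → 70 °C; aq. NaOAc
Reagents that add atoms: N,N-dimethylformamide, CN(C)C=O; water, O
Why: Vilsmeier–Haack formylation: the chloroiminium electrophile should attack the position para to one benzyloxy group and ortho to the other (two equivalent sites), not the carbon between the two ethers, as is usual for resorcinol diethers. Aqueous hydrolysis of the iminium salt gives the aldehyde.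

Step 6
Reactants: 12 2,4-bis(benzyloxy)-6-pentylbenzaldehyde
Product: 13 2,4-bis(benzyloxy)-6-pentylbenzoic acid
Conditions: NaClO2, NaH2PO4, 2-methyl-2-butene, t-BuOH/THF/H2O, rt
Reagents that add atoms: sodium chlorite, [Na+].[O-]Cl=O
Why: Pinnick oxidation: chlorous acid adds to the aldehyde and the adduct fragments to the acid. The alkene traps the hypochlorous acid, so the electron-rich ring should not be chlorinated, and the benzyl ethers are inert.

Step 7
Reactants: 13 2,4-bis(benzyloxy)-6-pentylbenzoic acid; 8 [4-(tert-butoxycarbonyl)-3-methoxy-5-pentylphenyl]boronic acid
Product: 14 tert-butyl 4-[2,4-bis(benzyloxy)-6-pentylbenzoyloxy]-2-methoxy-6-pentylbenzoate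
Conditions: Cu(OTf)2 (0.4 equiv), urea (2 equiv), 13 (1.5 equiv), 4 Å molecular sieves, EtOAc, 60 °C, dry air
Reagents that add atoms: none
Why: Chan–Lam esterification, the oxidative copper-mediated coupling of an arylboronic acid with an O–H nucleophile, here a carboxylic acid. Divalent copper should first exchange triflate for the carboxylate of 13, with urea taking up the triflic acid and serving as a weak ligand; the aryl group of 8 then passes from boron to copper, further oxidation gives a trivalent copper aryl carboxylate, and reductive elimination forms the bond from the carboxylate oxygen to C4 of ring B while air returns monovalent copper to the divalent state. No ring is closed and no stereocentre is created. The step needs chemoselectivity for carboxylate O-arylation over protodeboronation, over oxidative hydroxylation to the phenol (and diaryl ether from it) and over biaryl homocoupling. The substrates should secure this: the reacting acid is the only O–H or N–H group in either partner, the boron-bearing carbon has hydrogen at both ortho positions so aryl transfer is fast, and the carboxylate oxygen lies outside the pocket of the C2 benzyloxy and C6 pentyl groups that shields the carbonyl carbon. Molecular sieves and the excess of 13 keep water from competing as the oxygen nucleophile, and the surplus acid is recoverable by extraction into aqueous bicarbonate. The buffered medium should leave the tert-butyl ester and both benzyl ethers unchanged.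

Step 8
Reactants: 14 tert-butyl 4-[2,4-bis(benzyloxy)-6-pentylbenzoyloxy]-2-methoxy-6-pentylbenzoate
Product: 15 4-[2,4-bis(benzyloxy)-6-pentylbenzoyloxy]-2-methoxy-6-pentylbenzoic acid
Conditions: TFA/CH2Cl2 (1:4), 0 °C → rt
Reagents that add atoms: none
Why: Acidolysis of the tert-butyl ester by alkyl–oxygen cleavage: protonation and loss of the tert-butyl cation as 2-methylpropene. No carbonyl carbon is attacked, so the aryl ester should remain, and aryl benzyl ethers tolerate brief exposure to cold trifluoroacetic acid.

Step 9
Reactants: 15 4-[2,4-bis(benzyloxy)-6-pentylbenzoyloxy]-2-methoxy-6-pentylbenzoic acid
Product: 16 4-(2,4-dihydroxy-6-pentylbenzoyloxy)-2-methoxy-6-pentylbenzoic acid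
Conditions: H2 (1 atm), 10% Pd/C, EtOAc, rt
Reagents that add atoms: none
Why: Catalytic hydrogenolysis of the two benzylic C–O bonds; the aryl ester, the acid, the methyl ether and the arene rings are inert under these conditions, and a non-nucleophilic solvent excludes transesterification of the depside link.

## Compound list

1 | 2-methoxy-6-methylbenzoic acid | COc1cccc(C)c1C(=O)O | starting material
2 | 1-iodobutane | CCCCI | starting material
3 | lithium 2-(lithiomethyl)-6-methoxybenzoate | [Li]Cc1cccc(OC)c1C(=O)O[Li] | intermediate
4 | 2-methoxy-6-pentylbenzoic acid | CCCCCc1cccc(OC)c1C(=O)O | intermediate
5 | tert-butyl 2-methoxy-6-pentylbenzoate | CCCCCc1cccc(OC)c1C(=O)OC(C)(C)C | intermediate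
6 | bis(pinacolato)diboron | CC1(C)OB(B2OC(C)(C)C(C)(C)O2)OC1(C)C | starting material
7 | tert-butyl 2-methoxy-6-pentyl-4-(4,4,5,5-tetramethyl-1,3,2-dioxaborolan-2-yl)benzoate | CCCCCc1cc(B2OC(C)(C)C(C)(C)O2)cc(OC)c1C(=O)OC(C)(C)C | intermediate
8 | [4-(tert-butoxycarbonyl)-3-methoxy-5-pentylphenyl]boronic acid | CCCCCc1cc(B(O)O)cc(OC)c1C(=O)OC(C)(C)C | intermediate
9 | olivetol (5-pentylbenzene-1,3-diol) | CCCCCc1cc(O)cc(O)c1 | starting material
10 | 1,3-bis(benzyloxy)-5-pentylbenzene | CCCCCc1cc(OCc2ccccc2)cc(OCc2ccccc2)c1 | intermediate
11 | N-[2,4-bis(benzyloxy)-6-pentylbenzylidene]-N-methylmethanaminium chloride | CCCCCc1cc(OCc2ccccc2)cc(OCc2ccccc2)c1C=[N+](C)C.[Cl-] | intermediate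
12 | 2,4-bis(benzyloxy)-6-pentylbenzaldehyde | CCCCCc1cc(OCc2ccccc2)cc(OCc2ccccc2)c1C=O | intermediate
13 | 2,4-bis(benzyloxy)-6-pentylbenzoic acid | CCCCCc1cc(OCc2ccccc2)cc(OCc2ccccc2)c1C(=O)O | intermediate
14 | tert-butyl 4-[2,4-bis(benzyloxy)-6-pentylbenzoyloxy]-2-methoxy-6-pentylbenzoate | CCCCCc1cc(OCc2ccccc2)cc(OCc2ccccc2)c1C(=O)Oc1cc(CCCCC)c(C(=O)OC(C)(C)C)c(OC)c1 | intermediate
15 | 4-[2,4-bis(benzyloxy)-6-pentylbenzoyloxy]-2-methoxy-6-pentylbenzoic acid | CCCCCc1cc(OCc2ccccc2)cc(OCc2ccccc2)c1C(=O)Oc1cc(CCCCC)c(C(=O)O)c(OC)c1 | intermediate
16 | 4-(2,4-dihydroxy-6-pentylbenzoyloxy)-2-methoxy-6-pentylbenzoic acid | CCCCCc1cc(O)cc(O)c1C(=O)Oc1cc(CCCCC)c(C(=O)O)c(OC)c1 | target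

## Step count and risks

Total steps: 9. Longest linear sequence: 6 (steps 1, 2, 3, 7, 8, 9, or equally steps 4, 5, 6, 7, 8, 9).

Step 7 (key step). Protodeboronation and oxidative hydroxylation of the boron partner may outrun the carbon–oxygen coupling, because a carboxylate is a weak partner for the aryl copper species and the reaction is run warm in air. Triflic acid set free from Cu(OTf)2 may also strip the tert-butyl group and expose a second carboxylate that can itself be arylated. The fallback forms the acyl–oxygen bond instead of the aryl–oxygen bond. It sets out from 8, which would be oxidised with aqueous H2O2 in THF to tert-butyl 4-hydroxy-2-methoxy-6-pentylbenzoate F1. F1 would be acylated with 13 under Steglich conditions (DCC, DMAP, CH2Cl2), a method that tolerates di-ortho-substituted benzoic acids with phenols, and the route is rejoined at 14.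

Step 3. Borylation may not be fully site-selective next to the small methoxy group, or may go twice. Boron may also be lost, or boroxine mixtures form, during the in-flask cleavage of pinacol, leaving a boronic acid that cannot be purified by chromatography. The fallback sets out from 7, which would be isolated by chromatography, so that positional isomers are removed at this stage, and transesterified with diethanolamine to the crystalline tert-butyl 4-(1,3,6,2-dioxazaborocan-2-yl)-2-methoxy-6-pentylbenzoate F2. Brief two-phase hydrolysis with dilute aqueous HCl and ether would return to 8.

Step 1. Deprotonation of the methyl group may be incomplete, or proton exchange and double alkylation may occur, giving mixtures of homologous acids that are hard to separate. The fallback sets out from 1, which would be esterified first with the same imidate to tert-butyl 2-methoxy-6-methylbenzoate F3. F3 would be deprotonated with lithium diisopropylamide at −78 °C to tert-butyl 2-(lithiomethyl)-6-methoxybenzoate F4 and alkylated with 2. The route is rejoined at 5, a neutral ester that can be chromatographed; the bulky ester group should suppress self-condensation.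

Step 5. The electrophile may partly attack between the two ethers, and the hot acidic medium may remove a benzyl group. The fallback sets out from 10, which would be brominated with N-bromosuccinimide in MeCN at 0 °C to 1,5-bis(benzyloxy)-2-bromo-3-pentylbenzene F5, where any positional isomer can be removed. Bromine–lithium exchange with n-BuLi in THF at −78 °C would give [2,4-bis(benzyloxy)-6-pentylphenyl]lithium F6, and CO2 followed by acid would return to the route at 13, bypassing 12.

Step 8. The benzyl ether ortho to the ester carbonyl may be partly lost in acid, and benzyl or tert-butyl cations may alkylate ring A. The fallback reverses the order. It sets out from 14, which would be hydrogenolysed (H2, Pd/C, EtOAc) to tert-butyl 4-(2,4-dihydroxy-6-pentylbenzoyloxy)-2-methoxy-6-pentylbenzoate F7. The ester would then be cleaved with TFA in CH2Cl2 in the presence of triethylsilane as a cation trap, arriving at 16.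

## Further compounds

F1 | step 7 | tert-butyl 4-hydroxy-2-methoxy-6-pentylbenzoate | CCCCCc1cc(O)cc(OC)c1C(=O)OC(C)(C)C
F2 | step 3 | tert-butyl 4-(1,3,6,2-dioxazaborocan-2-yl)-2-methoxy-6-pentylbenzoate | CCCCCc1cc(B2OCCNCCO2)cc(OC)c1C(=O)OC(C)(C)C
F3 | step 1 | tert-butyl 2-methoxy-6-methylbenzoate | COc1cccc(C)c1C(=O)OC(C)(C)C
F4 | step 1 | tert-butyl 2-(lithiomethyl)-6-methoxybenzoate | [Li]Cc1cccc(OC)c1C(=O)OC(C)(C)C
F5 | step 5 | 1,5-bis(benzyloxy)-2-bromo-3-pentylbenzene | CCCCCc1cc(OCc2ccccc2)cc(OCc2ccccc2)c1Br
F6 | step 5 | [2,4-bis(benzyloxy)-6-pentylphenyl]lithium | [Li]c1c(CCCCC)cc(OCc2ccccc2)cc1OCc1ccccc1
F7 | step 8 | tert-butyl 4-(2,4-dihydroxy-6-pentylbenzoyloxy)-2-methoxy-6-pentylbenzoate | CCCCCc1cc(O)cc(O)c1C(=O)Oc1cc(CCCCC)c(C(=O)OC(C)(C)C)c(OC)c1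
A1 | alternative 1 | benzyl 2-methoxy-4-(oct-2-ynoyloxy)-6-pentylbenzoate | CCCCCC#CC(=O)Oc1cc(CCCCC)c(C(=O)OCc2ccccc2)c(OC)c1
A2 | alternative 1 | 1-methoxy-1,3-bis(trimethylsilyloxy)buta-1,3-diene | COC(O[Si](C)(C)C)=CC(=C)O[Si](C)(C)C
A3 | alternative 1 | benzyl 4-(2,4-dihydroxy-6-pentylbenzoyloxy)-2-methoxy-6-pentylbenzoate | CCCCCc1cc(O)cc(O)c1C(=O)Oc1cc(CCCCC)c(C(=O)OCc2ccccc2)c(OC)c1
A4 | alternative 2 | benzyl 4-methoxy-2-oxo-6-pentyl-2H-pyran-5-carboxylate | CCCCCC1=C(C(=O)OCc2ccccc2)C(OC)=CC(=O)O1
A5 | alternative 2 | 1,1-bis(trimethylsilyloxy)ethene | C=C(O[Si](C)(C)C)O[Si](C)(C)C
A6 | alternative 2 | benzyl 4-hydroxy-2-methoxy-6-pentylbenzoate | CCCCCc1cc(O)cc(OC)c1C(=O)OCc1ccccc1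
A7 | alternative 3 | 4-[2,4-bis(benzyloxy)-6-pentylbenzoyloxy]-2-methoxybenzoic acid | CCCCCc1cc(OCc2ccccc2)cc(OCc2ccccc2)c1C(=O)Oc1ccc(C(=O)O)c(OC)c1
A8 | alternative 3 | potassium pentyltrifluoroborate | CCCCC[B-](F)(F)F.[K+]
A9 | alternative 3 | 4-[2,4-bis(benzyloxy)-6-pentylbenzoyloxy]-2-methoxy-6-pentylbenzoic acid | CCCCCc1cc(OCc2ccccc2)cc(OCc2ccccc2)c1C(=O)Oc1cc(CCCCC)c(C(=O)O)c(OC)c1
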